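Time was what I had to work with: I wanted the moment of most J in the flask, and the window around it, from earlier runs on solid D with reagent Z.

| flask | D | Z | remark | time |
|---|---|---|---|---|
| violet | 18 mM | 1.1 equiv | run made earlier |  |
| ochre | 18 mM | 1.8 equiv | run made earlier |  |
| red | 36 mM | 0.80 equiv | run made earlier |  |
| flask | 18 mM | 0.800 equiv |  | 6.0 d |

- violet (time / d: J / %, D / %): 0.500: 22.6, 77.1; 0.833: 37.3, 62.3; 1.04: 46.3, 52.2; 1.67: 73.1, 25.6; 2.50: 100.2, 0; 3.00: 99.5, 0; 5.00: 100.7, 0
- ochre (time / d: J / %, D / %): 0.500: 22.5, 75.7; 0.833: 37.1, 61.5; 1.04: 47.2, 51.7; 1.67: 76.2, 24.1; 2.50: 99.7, 0.2; 3.00: 100.2, 0; 5.00: 100.1, 0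
- red (time / d: J / %, D / %): 0.500: 11.8, 88.9; 1.04: 23.1, 76.8; 1.67: 38.1, 61.7; 3.00: 66.9, 32.6; 5.00: 77.7, 12.3

(readings scatter by 0.5 percentage points)

- the moment within 6.0 d at which there is most J
- the amount of J, in percent of the D charged, at that time
- earliest time at which at least nineteen twentieths of that best amount are there, in d
- latest time at which they still are, in d

- at the start none of D is in solution
- a reading or a percentage of J counts all its forms, free or not

I read one row of these tables, 1.04 d, where the three runs share a time. Violet held 46.3 % J and ochre 47.2 %, so going from 1.1 equiv to 1.8 equiv of Z moved J by about the scatter. Red, with twice the D, held half the percentage of violet. The zero of my scale was first order in D, where that percentage stays the same at either charge. Red sat far from that zero, yet in mM the runs agreed: violet gave 8.01 mM d⁻¹ and red 8.00 mM d⁻¹. I called this the feed rate, the J formed per litre and day while Z lasts, and took dissolution of D as the likely rate-limiting step.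

Taking one Z per J, Z was the limiting reagent of the flask, with a charge of 14.4 mM. Dividing by the feed rate, I reckoned Z gone at 1.80 d, with J at 80.0 %. Beyond that I had red's last reading at 5.00 d, past its own reckoned exhaustion at 3.59 d. Its 77.7 % J and 12.3 % D left 10.0 % of the charge unaccounted for, so something besides J was taking material, and I set no close for the window.

The forecast, holding that “the reaction is limited by dissolution of solid D”, gave 79.5 % at 1.8 d and a window from 1.69 d to 6 d. The flask gave 78.7 % at 2.17 d, with a window from 1.82 d to 3.28 d.

    D ⇌ E, rate k1*(cs1 - [E]) while solid is left; crystals form when [E] > cs1 (solubility = 2.40 mM, k = 4.03 × 10⁻⁵ s⁻¹)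
    E + Z → J (k = 0.114 L mol⁻¹ s⁻¹)
    E + J → X (k = 0.00229 L mol⁻¹ s⁻¹)
    G ⇌ J, rate k4*(cs4 - [J]) while solid is left; crystals form when [J] > cs4 (solubility = 1.70 mM, k = 0.00134 s⁻¹)

The flask's Z was down to 0.237 % of its charge at 2.17 d, later than my 1.80 d. The wearing away of Z held the flask's highest J to 78.7 %; without it the same run reached 99.5 %, an effect of 21 percentage points. The conversion of E + J into X was a part of the early close: taking that step away raised the highest J from 78.7 % to 80.0 % and changed the close of the window. Between 3.00 d and 6.00 d the flask's J fell from 75.8 % to 66.0 %, while X rose from 8.34 % to 28.0 %, twice that loss, as each X counts as two.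

For a neighbouring flask with 72 mM of D at the same 0.800 equiv, the feed rate puts exhaustion at 7.19 d, later than the 6.0 d limit, and J at that limit at 66.7 %. The computed flask gave 68.4 %, with 14 % of its Z left.

(Readings and results are calculated from invented constants, noise included.)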